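At early times of a run the starting complex, fed in over 4.0 s, swaps a leaving ligand for an incoming ligand and becomes the complex with one exchanged. We have the two earlier runs and want the amount of that complex at the end of each new flask.

all flasks: starting complex 0.17 M (fed, over 4.0 s)

| flask | incoming ligand | leaving ligand | remark | time |
|---|---|---|---|---|
| north | 0.025 M | 0.34 M | run made earlier; the fed solution adds 0.10 times the starting volume |  |
| north-west | 0.58 M | 0.34 M | run made earlier; the fed solution adds 0.10 times the starting volume |  |
| ash | 0.0500 M | 0.340 M | the fed solution adds 0.10 times the starting volume | 2.0 min |
| larch | 0.100 M | 0.340 M | the fed solution adds 0.10 times the starting volume | 2.0 min |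
| maple | 0.200 M | 0.340 M | the fed solution adds 0.10 times the starting volume | 2.0 min |
| cedar | 0.400 M | 0.340 M | the fed solution adds 0.10 times the starting volume | 2.0 min |
| birch | 0.800 M | 0.340 M | the fed solution adds 0.10 times the starting volume | 2.0 min |

- north (time / s: complex with one exchanged / %, starting complex / %): 15.0: 1.4, 98.9; 40.0: 2.9, 95.6; 80.0: 2.9, 92.7; 120: 3.2, 89.7
- north-west (time / s: complex with one exchanged / %, starting complex / %): 15.0: 24.7, 68.0; 40.0: 32.9, 35.8; 80.0: 20.6, 14.4; 120: 11.0, 7.3

(scatter of a reading: 0.5 percentage points)

- every charge counts on the volume at the start, and the solution that is fed holds the whole dose
- the analysis behind the earlier runs scatters by 0.5 percentage points, standard deviation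
- "hardly changes" means that all values lie within two and a half points (for a concentration: within two and a half percent of the largest)

- amount of complex with one exchanged at the end, in percent of the starting complex charged for ash, larch, maple, cedar, birch, in this order
- how that number moves from the first to the last of them (rises, then falls / rises all the way / hardly changes / falls, then rises / falls all the way)

We build the flask one process at a time. Take the first step by itself: between 15.0 s and 40.0 s, north-west shows the starting complex falling at 0.0257 s⁻¹, as a share of what is there. After dilution by the feed, north-west holds 0.527 M of incoming ligand, and that is our first answer for the ligand doing this work. But by the middle of that span, at one ligand per complex lost, 0.0743 M has been used, so going round once more gives 0.453 M.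

Now add the loss of the exchanged complex. In north, the two complexes together lose 5.6 percentage points between 40.0 s and 120 s, while the exchanged complex stands near 3.00%. We read from this an onward loss of 0.0233 s⁻¹, with the scatter of the analysis in it. That is a half-life of 29.7 s, shorter than the asked 2.0 min.

If we take the share of starting complex turned per second to go in proportion to ligand, the two rates meet at 0.479 M of ligand on the first answer and 0.412 M on the second. This is the balance ligand, the concentration in the flask at which starting complex is turned as fast, share for share, as exchanged complex is lost. In this picture of two processes, with ligand held steady below it, exchanged complex settles at a ratio to starting complex of ligand over balance ligand minus ligand; with ligand held steady above it, exchanged complex keeps gaining on starting complex.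

Last, ligand is consumed as the flask runs, so it does not stay steady. Ash holds 0.0455 M of ligand against 0.155 M of complex, so ligand is the limiting reagent there. Cedar starts at 0.364 M, below balance, and birch at 0.727 M, above it. We commit to a shape and no row of our own: a rise along the flasks, then a fall by birch.

The forecast gives 4.3%, 7.6%, 11.8%, 12.5% and 8.5%, so rises, then falls, and says “the yield peaks near 0.3 M”.

The flasks give 5.29%, 9.24%, 13.7%, 14.2% and 6.80%: rises, then falls, turning at 0.30 M of ligand charged.

    starting complex + incoming ligand → leaving ligand + complex with one exchanged (k = 0.0610 L mol⁻¹ s⁻¹)
    complex with one exchanged + incoming ligand → leaving ligand + complex with two exchanged (k = 0.0251 L mol⁻¹ s⁻¹)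
    complex with two exchanged + incoming ligand → leaving ligand + complex with three exchanged (k = 0.185 L mol⁻¹ s⁻¹)
    complex with one exchanged → over-reaction product (k = 0.0206 s⁻¹)

In ash at 0.728 min, the complex with one exchanged has a half-life of 0.56 min by turning into over-reaction product, shorter than the 15 min by taking a second incoming ligand. That first half-life is also short against the 2.0 min. Against the balance ligand of 0.412 M, cedar ends with 0.189 M of ligand; the ratio rule, with that end value taken as if it had been held steady, gives 0.848, and cedar stands at 0.864. Birch ends above balance with 0.464 M, holding 6.80% of exchanged complex against 2.05% of starting complex.

The runs are simulated for an exercise, and the scatter is random.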